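# Proposed synthesis of the (R)-dihydrofurano-isoflavone 20 by a quinone methide (4+1) annulation

## Analysis of the target

- Target 20 is a 5,7,2'-trihydroxyisoflavone. Ring A (C4a to C8a, hydroxyls at C5 and C7) is fused to the pyranone ring C (O1, C2, C3, C4), and ring B is attached through C1' to C3.
- Ring B is contiguously tetrasubstituted: C1' (chromone), C2' (OH), C3' (benzylic CH2) and C4' (ether oxygen). C3' and C4' are bridged by a dihydrofuran, ring D (O1''–C2''–C3''–C3'–C4'), and C2'' carries a 2-hydroxypropan-2-yl group.
- C2'' is the only stereocentre and is R. Nothing else in the molecule can relay it, so it must come from a reagent, a catalyst or a chiral building block and then survive every later step.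
- The sensitive groups are:
  - the tertiary alcohol beta to the ring D oxygen, which strong acid can dehydrate or ring-expand to a hydroxychroman;
  - C2 of the chromone, which hydroxide attacks;
  - the C2=C3 bond, which can be hydrogenated;
  - three phenols, one of them chelated to the C4 carbonyl.
- The main difficulty is the regiochemistry of ring B. C3' lies between two oxygens, so a classical prenyl-phenol cyclisation has to choose between the 2'- and 4'-hydroxyl, and C1' must then be functionalised selectively next to C2'.
- The strategy rests on one feature: O1'', C4', C3' and C3'' are the four atoms of an ortho-quinone methide of a 2-substituted resorcinol, and C2'' is a single carbon that caps them.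
- That resorcinol has a mirror plane through C3'. Either oxygen can close ring D with the same result, and the oxygen left over is the 2'-hydroxyl, placed to direct a one-carbon unit onto C1'.

## Retrosynthetic reasoning

**20 from 19.** The three phenols are unmasked last. Benzyl ethers are chosen because their removal is neutral, which suits the tertiary alcohol and the chromone. The forward step must cleave three O–benzyl bonds without reducing C2=C3.

**19 from 17.** Ring C is cut at O1–C2 and at C3–C1'. This leads back to the 2'-hydroxychalcone 17, in which ring B sits on the beta carbon. An oxidative 1,2-aryl shift moves ring B to the alpha carbon and leaves the beta carbon as the acetal 18, which closes onto the free ring A hydroxyl. The cut is made here because it lets ring B enter as an aldehyde. An aldehyde at C1' is what the 2'-hydroxyl can direct, whereas a halide or boron at C1' would have to be placed against the competing position para to that hydroxyl. Ring B carries oxygen ortho and para to C1', so it is a good migrating group.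

**17 from 14 and 16.** The enone C=C bond is cut by an aldol condensation between aldehyde 14 and methyl ketone 16. This is the convergent point of the route, since 16 is one step from 15. The forward reaction only has to form the E-enone; the stereocentre is remote and has no acidic hydrogen.

**14 from 13, and 13 from 12.** The benzyl ether on the 2'-oxygen is removed, then the C1'–CHO bond is cut. In phenol 12 the hydroxyl has one free ortho position (C5 of the dihydrobenzofuran, the future C1'); the other ortho carbon is the ring fusion. A phenoxide-directed formylation therefore has no regiochemical choice. The benzyl group is needed later so that this oxygen cannot compete with the ring A hydroxyl for the acetal carbon.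

**12 from 11.** The two C–CH3 bonds of the tertiary alcohol are cut, leaving the ester 11. The ester is the acceptor group that stabilises the ylide in the key step, so it does two jobs. The forward double methyl addition must outrun enolisation at C2.

**11 from 3 and 7 (key disconnection).** Ring D is cut at C3''–C2'' and at O1''–C2''. This removes the single carbon C2'' as the ylide 9 of salt 7 and leaves the quinone methide 8, which is released from sulfone 3 by base. Both ring bonds and the stereocentre form in one operation through betaine 10. The precursor is symmetric, so no protecting group has to tell the two oxygens apart. The forward reaction must make the C–C bond by conjugate addition, make the C–O bond by displacement of the ammonium group, and let the chiral ammonium group fix the configuration at C2''.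

**3 from 2, and 2 from 1.** The benzylic C–S bond is cut to the benzylic alcohol 2, which comes from aldehyde 1 by hydride reduction. The sulfonyl group serves only as a base-labile leaving group that stores the quinone methide.

**7 from 5 and 6, and 5 from 4.** The N–CH2 bond of the salt is cut to the tertiary amine 5 and the bromoacetate 6. Amine 5 is the O-methyl ether of the alkaloid 4. Capping the hydroxyl of 4 removes a nucleophile that could be alkylated or could lactonise onto the ester.

**16 from 15.** Two O–benzyl bonds are cut. The hydroxyl hydrogen-bonded to the ketone stays free and later becomes O1 of ring C.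

## Alternatives that were turned down

**Alternative 1: rhodium-catalysed oxidative annulation of a salicylaldehyde with a silyl alkyne.**
- Disconnection: ring C is cut at C4–C3 and O1–C2, giving the ring A salicylaldehyde A2 and the ring B aryl(trimethylsilyl)alkyne A3.
- Forward key step: [Cp*RhCl2]2 (trivalent rhodium) with Cu(OAc)2 as oxidant activates the aldehyde C–H of A2, inserts A3 and closes ring C to the 2-silyl isoflavone A1. Protodesilylation and debenzylation would then lead to 20.
- For: the chromone is assembled convergently in one step, no stoichiometric heavy-metal oxidant is needed, and the silyl group should steer the aryl carbon to C3.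
- Against: A3 must already contain ring D and its stereocentre, so the only stereochemical problem is left unsolved. A3 would most plausibly be made from aldehyde 14 by alkynylation and silylation, so nothing upstream is saved. The alkyne is flanked by an ortho benzyloxy group, and insertion into a hindered, electron-rich acyl–rhodium bond has to compete with decarbonylation. A further desilylation is needed on a chromone that is sensitive to fluoride and base.
- Comparison: this alternative is stronger on convergence at ring C and on avoiding thallium. The chosen strategy instead makes ring D, its stereocentre and the ring B substitution pattern in one step from a symmetric precursor, and it reaches ring C through shorter, classical chemistry.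

**Alternative 2: three-component carbonylative coupling around the C4 carbonyl.**
- Disconnection: the bonds C4a–C4 and C4–C3 are cut on both sides of the carbonyl, giving the ring A aryl iodide A5, carbon monoxide A7 and the ring B benzylzinc chloride A6.
- Forward key step: Pd(PPh3)4 (zerovalent palladium) joins the three components to the fully protected deoxybenzoin A4. C2 would then be inserted as a one-carbon unit.
- For: ring A is symmetric, so no regiochemistry arises there, and closing a deoxybenzoin to an isoflavone is well established and thallium-free.
- Against: A5 is electron-rich and has two ortho alkoxy groups, so oxidative addition and CO insertion are slow. Direct coupling without CO would give a diarylmethane. A6 needs reduction, halogenation and zinc insertion from an aldehyde such as 14, plus a silyl ether on the tertiary alcohol. A4 has no free ortho hydroxyl, so a deprotection must precede C2 insertion, and the ring B hydroxyl can then condense with the ketone to a benzofuran. The stereocentre is again assumed rather than made.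
- Comparison: this alternative is as good as the chosen route in its end game and avoids thallium. It is longer by several steps, and the chosen route forms the same C–C framework with a simple aldol condensation.

**Alternative 3: enantioselective carbene C–H insertion closing the dihydrofuran.**
- Disconnection: only the C3''–C2'' bond of ring D is cut, leading to the tosylhydrazone A9 of an ortho-alkoxybenzaldehyde.
- Forward key step: a chiral cobalt porphyrin Co(Por*) (divalent cobalt) with Cs2CO3 generates a carbene radical that abstracts a hydrogen atom from the O–CH2 group and recombines, giving the dihydrobenzofuran A8. Desilylation of A8 would give 12.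
- For: the chiral source is catalytic, the complete side chain is already in place so no Grignard step is needed, and no quinone methide is involved. On these three points it is stronger than the chosen route.
- Against: the C–H bond to be attacked lies next to a quaternary carbon that bears a bulky silyloxy group, and the carbene carbon is flanked by two ortho oxygen substituents. The rate and enantioselectivity in such a congested case are hard to foresee. The two oxygens of the resorcinol must be differentiated (one silylated, one alkylated with a neopentyl-type fragment), which costs several steps and gives up the symmetry. The chiral porphyrin is itself a multistep ligand.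
- Comparison: the chosen strategy uses a stoichiometric chiral amine, but it is made in one step from an inexpensive alkaloid and is recovered. The chosen route reaches its key precursor in two steps, forms both ring D bonds at once, and leaves a free hydroxyl that is used directly to direct the next C–C bond.

Key step: step 5

Assumption: the ammonium group built on the quinidine skeleton is taken to favour the R configuration at the new stereocentre. The sense of induction for a quinone methide without a substituent on its methylene carbon cannot be predicted with confidence; if it proved opposite, the pseudoenantiomeric alkaloid skeleton would be used in steps 3 to 5 without other change.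

## Route

Step 1
Reactants: 1 2,6-dihydroxybenzaldehyde
Product: 2 2-(hydroxymethyl)benzene-1,3-diol
Conditions: NaBH4, EtOH, 0 °C; then aq NH4Cl to pH 6–7
Reagents that add atoms: none
Why: Hydride reduction of an aryl aldehyde with NaBH4; the phenols are only deprotonated, and the cold, near-neutral quench avoids the acid that would ionise the electron-rich benzylic alcohol, which is used at once.

Step 2
Reactants: 2 2-(hydroxymethyl)benzene-1,3-diol
Product: 3 2-[(4-methylbenzenesulfonyl)methyl]benzene-1,3-diol
Conditions: TolSO2Na (3 equiv), HCO2H/H2O, rt
Reagents that add atoms: sodium p-toluenesulfinate, Cc1ccc(cc1)S(=O)[O-].[Na+]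
Why: Acid-promoted ionisation of the ortho-hydroxybenzylic alcohol gives a stabilised benzylic cation (a protonated quinone methide) that the sulfinate captures at sulfur, the standard preparation of 2-(sulfonylmethyl)phenols; the excess of sulfinate should outcompete alkylation of a second resorcinol ring.

Step 3
Reactants: 4 quinidine
Product: 5 9-O-methylquinidine
Conditions: NaH, DMF, 0 °C to rt; then MeI (1.0 equiv), 0 °C
Reagents that add atoms: iodomethane, CI
Why: Williamson ether synthesis; the preformed alkoxide is far more nucleophilic than either nitrogen when one equivalent of MeI is added cold, and the methyl ether removes a hydroxyl that could otherwise be alkylated or attack the ester in steps 4 and 5.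

Step 4
Reactants: 5 9-O-methylquinidine; 6 tert-butyl bromoacetate
Product: 7 N-(2-tert-butoxy-2-oxoethyl)-9-O-methylquinidinium bromide (alkylated at the quinuclidine nitrogen)
Conditions: THF, rt; precipitation and trituration with Et2O
Reagents that add atoms: none
Why: Menshutkin quaternisation at the sp3 quinuclidine nitrogen, which is much more nucleophilic than the quinoline nitrogen; isolating the salt by precipitation ensures that no free alkylating agent enters the key step.

Step 5
Reactants: 3 2-[(4-methylbenzenesulfonyl)methyl]benzene-1,3-diol; 7 N-(2-tert-butoxy-2-oxoethyl)-9-O-methylquinidinium bromide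
Product: 11 tert-butyl (2R)-4-hydroxy-2,3-dihydro-1-benzofuran-2-carboxylate, via ortho-quinone methide 8 (not isolated), via ammonium ylide 9 (not isolated), via betaine 10 (not isolated)
Conditions: 7 (1.3 equiv), Cs2CO3 (4 equiv), CH2Cl2, 0 °C to rt; 5 recovered by acid extraction
Reagents that add atoms: none
Why: Cs2CO3 deprotonates a phenol of 3 and expels p-toluenesulfinate in a 1,4-elimination to give quinone methide 8 in low stationary concentration, while the same base converts salt 7 into the ester-stabilised ammonium ylide 9. Conjugate addition of the ylide carbon to the exocyclic CH2 of 8 forms the C3–C2 bond and restores the aromatic ring, giving betaine 10. The phenoxide of 10 then displaces the quinuclidinium nitrogen at the alpha carbon in a 5-exo-tet SN2 closure with inversion, which forms the O1–C2 bond, closes the dihydrofuran ring and releases 5. This is the known (4+1) annulation of ortho-quinone methides from 2-(sulfonylalkyl)phenols with cinchona-derived ammonium ylides, applied here to an unsubstituted methylene terminus. The single new stereocentre C2 is under reagent control: the alpha carbon of 10 is acidic and epimerises through the ylide, and the chiral ammonium group decides which epimer (the alpha-S one) reaches the backside-attack geometry faster, so that inversion delivers R. Regioselectivity is not an issue because the two hydroxyls of 3 are related by a mirror plane and closure through either gives the same product, the other remaining as the future 2'-hydroxyl. Carbon- over oxygen-alkylation is secured by the preformed salt 7 (no free bromoacetate) and by the reversible re-addition of sulfinate, which keeps 8 scarce and disfavours its dimerisation.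

Step 6
Reactants: 11 tert-butyl (2R)-4-hydroxy-2,3-dihydro-1-benzofuran-2-carboxylate
Product: 12 (2R)-2-(2-hydroxypropan-2-yl)-2,3-dihydro-1-benzofuran-4-ol
Conditions: MeMgBr (6 equiv), CeCl3, THF, −78 to 0 °C; aq NH4Cl
Reagents that add atoms: methylmagnesium bromide, C[Mg]Br
Why: Double addition of a methyl organometallic to an ester (Grignard reaction, cerium-modified to favour addition over enolisation at C2–H, so the configuration is kept); the first equivalent converts the phenol into its phenoxide, which protects it in the flask.

Step 7
Reactants: 12 (2R)-2-(2-hydroxypropan-2-yl)-2,3-dihydro-1-benzofuran-4-ol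
Product: 13 (2R)-4-hydroxy-2-(2-hydroxypropan-2-yl)-2,3-dihydro-1-benzofuran-5-carbaldehyde
Conditions: MgCl2, Et3N, (CH2O)n, MeCN, reflux; dilute HCl work-up, cold
Reagents that add atoms: paraformaldehyde (as formaldehyde), C=O
Why: Magnesium phenoxide-directed ortho-formylation (Casiraghi–Skattebøl): formaldehyde is delivered within the magnesium chelate to the only free ortho position C5, the other ortho carbon being the ring fusion C3a, and the hydroxymethyl intermediate is oxidised by hydride transfer to a second formaldehyde; the para position C7 is not reached by this chelate-bound mechanism.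

Step 8
Reactants: 13 (2R)-4-hydroxy-2-(2-hydroxypropan-2-yl)-2,3-dihydro-1-benzofuran-5-carbaldehyde
Product: 14 (2R)-4-(benzyloxy)-2-(2-hydroxypropan-2-yl)-2,3-dihydro-1-benzofuran-5-carbaldehyde
Conditions: BnBr, K2CO3, DMF, 50 °C
Reagents that add atoms: benzyl bromide, BrCc1ccccc1
Why: Williamson etherification of the phenol; K2CO3 does not deprotonate the tertiary alcohol, and the benzyl ether keeps this oxygen from competing for the acetal carbon or being oxidised in step 11.

Step 9
Reactants: 15 1-(2,4,6-trihydroxyphenyl)ethan-1-one
Product: 16 1-[2,4-bis(benzyloxy)-6-hydroxyphenyl]ethan-1-one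
Conditions: BnBr (2.1 equiv), K2CO3, DMF, rt to 40 °C; crystallisation
Reagents that add atoms: benzyl bromide, BrCc1ccccc1
Why: Williamson etherification; the hydroxyl hydrogen-bonded to the ketone carbonyl is the least nucleophilic, so two equivalents cap the para hydroxyl and one ortho hydroxyl, and over- or C-benzylated material is removed by crystallisation.

Step 10
Reactants: 14 (2R)-4-(benzyloxy)-2-(2-hydroxypropan-2-yl)-2,3-dihydro-1-benzofuran-5-carbaldehyde; 16 1-[2,4-bis(benzyloxy)-6-hydroxyphenyl]ethan-1-one
Product: 17 (2E)-1-[2,4-bis(benzyloxy)-6-hydroxyphenyl]-3-[(2R)-4-(benzyloxy)-2-(2-hydroxypropan-2-yl)-2,3-dihydro-1-benzofuran-5-yl]prop-2-en-1-one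
Conditions: KOH (50% aq), EtOH/THF, rt; then cold dilute HCl to pH 5
Reagents that add atoms: none
Why: Claisen–Schmidt condensation of a non-enolisable aryl aldehyde with an aryl methyl ketone; E1cB dehydration gives the conjugated E-enone, and the stereocentre bears no acidic hydrogen and is untouched by hydroxide.

Step 11
Reactants: 17 (2E)-1-[2,4-bis(benzyloxy)-6-hydroxyphenyl]-3-[(2R)-4-(benzyloxy)-2-(2-hydroxypropan-2-yl)-2,3-dihydro-1-benzofuran-5-yl]prop-2-en-1-one
Product: 19 5,7-bis(benzyloxy)-3-[(2R)-4-(benzyloxy)-2-(2-hydroxypropan-2-yl)-2,3-dihydro-1-benzofuran-5-yl]-4H-chromen-4-one, via dimethyl acetal 18 (not isolated)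
Conditions: Tl(NO3)3·3H2O (1.2 equiv), MeOH/HC(OMe)3, rt; then 2 M HCl, MeOH/THF, 50 °C
Reagents that add atoms: none
Why: Oxidative rearrangement of a 2'-hydroxychalcone: oxythallation of the enone by trivalent thallium is followed by a 1,2-shift of the electron-rich ring B from the beta to the alpha carbon with loss of TlNO3 (monovalent thallium), and methanol traps the beta carbon as acetal 18. Acid then closes ring C by attack of the free ring A hydroxyl on the acetal carbon and loss of methanol; the acid is kept dilute and the time short for the sake of the tertiary alcohol.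

Step 12
Reactants: 19 5,7-bis(benzyloxy)-3-[(2R)-4-(benzyloxy)-2-(2-hydroxypropan-2-yl)-2,3-dihydro-1-benzofuran-5-yl]-4H-chromen-4-one
Product: 20 5,7-dihydroxy-3-[(2R)-4-hydroxy-2-(2-hydroxypropan-2-yl)-2,3-dihydro-1-benzofuran-5-yl]-4H-chromen-4-one
Conditions: H2 (1 atm), 10% Pd/C, EtOAc/MeOH, rt; stopped after uptake of three equivalents
Reagents that add atoms: none
Why: Hydrogenolysis of three benzyl aryl ethers under neutral conditions; the C–O bonds of ring D are an aryl–O and a non-benzylic alkyl–O bond and are not cleaved, and monitoring the uptake protects the C2=C3 bond.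

## Compound list

1 | 2,6-dihydroxybenzaldehyde | O=Cc1c(O)cccc1O | starting material
2 | 2-(hydroxymethyl)benzene-1,3-diol | OCc1c(O)cccc1O | intermediate
3 | 2-[(4-methylbenzenesulfonyl)methyl]benzene-1,3-diol | Cc1ccc(cc1)S(=O)(=O)Cc1c(O)cccc1O | intermediate
4 | quinidine, (9S)-6'-methoxycinchonan-9-ol | COc1ccc2nccc([C@@H]([C@H]3C[C@@H]4CCN3C[C@@H]4C=C)O)c2c1 | starting material
5 | 9-O-methylquinidine | COc1ccc2nccc([C@@H]([C@H]3C[C@@H]4CCN3C[C@@H]4C=C)OC)c2c1 | intermediate
6 | tert-butyl bromoacetate | CC(C)(C)OC(=O)CBr | starting material
7 | N-(2-tert-butoxy-2-oxoethyl)-9-O-methylquinidinium bromide | COc1ccc2nccc([C@@H]([C@H]3C[C@@H]4CC[N@@+]3(CC(=O)OC(C)(C)C)C[C@@H]4C=C)OC)c2c1.[Br-] | intermediate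
8 | 5-hydroxy-6-methylidenecyclohexa-2,4-dien-1-one (ortho-quinone methide) | C=C1C(=O)C=CC=C1O | intermediate (not isolated)
9 | ammonium ylide formed from 7 by loss of HBr | COc1ccc2nccc([C@@H]([C@H]3C[C@@H]4CC[N@@+]3([CH-]C(=O)OC(C)(C)C)C[C@@H]4C=C)OC)c2c1 | intermediate (not isolated)
10 | betaine, tert-butyl (2S)-3-(2-hydroxy-6-oxidophenyl)-2-(9-O-methylquinidinium-1-yl)propanoate (the epimer that closes; it equilibrates with the 2R epimer) | COc1ccc2nccc([C@@H]([C@H]3C[C@@H]4CC[N@@+]3([C@@H](Cc5c([O-])cccc5O)C(=O)OC(C)(C)C)C[C@@H]4C=C)OC)c2c1 | intermediate (not isolated)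
11 | tert-butyl (2R)-4-hydroxy-2,3-dihydro-1-benzofuran-2-carboxylate | CC(C)(C)OC(=O)[C@H]1Cc2c(cccc2O)O1 | intermediate
12 | (2R)-2-(2-hydroxypropan-2-yl)-2,3-dihydro-1-benzofuran-4-ol | CC(C)(O)[C@H]1Cc2c(cccc2O)O1 | intermediate
13 | (2R)-4-hydroxy-2-(2-hydroxypropan-2-yl)-2,3-dihydro-1-benzofuran-5-carbaldehyde | CC(C)(O)[C@H]1Cc2c(ccc(C=O)c2O)O1 | intermediate
14 | (2R)-4-(benzyloxy)-2-(2-hydroxypropan-2-yl)-2,3-dihydro-1-benzofuran-5-carbaldehyde | CC(C)(O)[C@H]1Cc2c(ccc(C=O)c2OCc3ccccc3)O1 | intermediate
15 | 1-(2,4,6-trihydroxyphenyl)ethan-1-one | CC(=O)c1c(O)cc(O)cc1O | starting material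
16 | 1-[2,4-bis(benzyloxy)-6-hydroxyphenyl]ethan-1-one | CC(=O)c1c(O)cc(OCc2ccccc2)cc1OCc3ccccc3 | intermediate
17 | (2E)-1-[2,4-bis(benzyloxy)-6-hydroxyphenyl]-3-[(2R)-4-(benzyloxy)-2-(2-hydroxypropan-2-yl)-2,3-dihydro-1-benzofuran-5-yl]prop-2-en-1-one | CC(C)(O)[C@H]1Cc2c(ccc(/C=C/C(=O)c3c(O)cc(OCc4ccccc4)cc3OCc5ccccc5)c2OCc6ccccc6)O1 | intermediate
18 | 1-[2,4-bis(benzyloxy)-6-hydroxyphenyl]-2-[(2R)-4-(benzyloxy)-2-(2-hydroxypropan-2-yl)-2,3-dihydro-1-benzofuran-5-yl]-3,3-dimethoxypropan-1-one (both epimers at C2 of the propanone) | CC(C)(O)[C@H]1Cc2c(ccc(C(C(OC)OC)C(=O)c3c(O)cc(OCc4ccccc4)cc3OCc5ccccc5)c2OCc6ccccc6)O1 | intermediate (not isolated)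
19 | 5,7-bis(benzyloxy)-3-[(2R)-4-(benzyloxy)-2-(2-hydroxypropan-2-yl)-2,3-dihydro-1-benzofuran-5-yl]-4H-chromen-4-one | CC(C)(O)[C@H]1Cc2c(ccc(-c3coc4cc(OCc5ccccc5)cc(OCc6ccccc6)c4c3=O)c2OCc7ccccc7)O1 | intermediate
20 | 5,7-dihydroxy-3-[(2R)-4-hydroxy-2-(2-hydroxypropan-2-yl)-2,3-dihydro-1-benzofuran-5-yl]-4H-chromen-4-one | CC(C)(O)[C@H]1Cc2c(ccc(-c3coc4cc(O)cc(O)c4c3=O)c2O)O1 | target

## Step count and least certain steps

Total step count: 12. Longest linear sequence: 9 steps (steps 1, 2, 5, 6, 7, 8, 10, 11 and 12, from 1 to 20). Steps 3 and 4 (chiral salt) and step 9 (ring A ketone) are side branches.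

**Step 5 (key step).**
- Most likely failure: too little discrimination between the two epimeric betaines. The methylene carbon has no substituent, so there is no second stereocentre and no steric bias at the quinone methide terminus. All of the selectivity must come from the chiral ammonium group during epimerisation and ring closure.
- Second failure mode: loss of the quinone methide by self-dimerisation. The remaining hydroxyl of 8 is a vinylogous acid and will be deprotonated, so the acceptor is an anion and reacts more slowly with the ylide.
- Fallback: racemic annulation followed by resolution, setting out from 3 and 6 and returning at 11. Compound 6 and dimethyl sulfide would give (2-tert-butoxy-2-oxoethyl)dimethylsulfonium bromide F1. Its stabilised sulfonium ylide can be used in excess with 3 and Cs2CO3 and should give racemic tert-butyl 4-hydroxy-2,3-dihydro-1-benzofuran-2-carboxylate F2. Preparative chromatography on a polysaccharide chiral stationary phase would then give 11, at the cost of half the material.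

**Step 2 (with step 1).**
- Most likely failure: self-condensation. The benzylic cation that the sulfinate should capture can instead alkylate a second, very electron-rich resorcinol ring. Over-reduction of 1 to the methyl compound through the same quinone methide is a lesser risk in step 1.
- Fallback: the phenols are capped during the substitution, setting out from 1 and returning at 3. Benzylation of 1 would give 2,6-bis(benzyloxy)benzaldehyde F3. NaBH4 reduction would give [2,6-bis(benzyloxy)phenyl]methanol F4. PBr3 would give 1,3-bis(benzyloxy)-2-(bromomethyl)benzene F5. SN2 displacement with sodium p-toluenesulfinate in DMF would give 1,3-bis(benzyloxy)-2-[(4-methylbenzenesulfonyl)methyl]benzene F6. Hydrogenolysis over Pd/C would then give 3.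

**Step 11.**
- Most likely failure: acid-promoted ionisation or dehydration of the tertiary alcohol during acetal formation and ring closure, together with oxidative degradation of the electron-rich ring B by trivalent thallium.
- Fallback: ring C is built first and ring B is attached by cross-coupling, setting out from 12 and 16 and returning at 19.
  - Ring B partner: amine-catalysed ortho-bromination of 12 with NBS would give (2R)-5-bromo-2-(2-hydroxypropan-2-yl)-2,3-dihydro-1-benzofuran-4-ol F7. Benzylation would give 2-[(2R)-4-(benzyloxy)-5-bromo-2,3-dihydro-1-benzofuran-2-yl]propan-2-ol F8. Miyaura borylation with Pd(dppf)Cl2 would give the pinacol boronate F9.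
  - Ring A/C partner: 16 and dimethylformamide dimethyl acetal would give the enaminone (2E)-1-[2,4-bis(benzyloxy)-6-hydroxyphenyl]-3-(dimethylamino)prop-2-en-1-one F10. Iodine would cyclise it to 5,7-bis(benzyloxy)-3-iodo-4H-chromen-4-one F11.
  - Suzuki coupling of F9 with F11 using Pd(PPh3)4 and K3PO4 would give 19 under conditions that are neither acidic nor oxidising.

**Step 6.**
- Most likely failure: partial loss of configuration at C2. Addition to the hindered tert-butyl ester is slow, so enolisation of the ester or of the intermediate methyl ketone can compete.
- Fallback: the ester is changed before the addition, setting out from 11 and returning at 12. Acidic methanolysis (HCl, MeOH) would exchange the tert-butyl group for methyl and give methyl (2R)-4-hydroxy-2,3-dihydro-1-benzofuran-2-carboxylate F12. The unhindered ester should add MeMgBr faster than it enolises, giving 12.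

## Further compounds

F1 | step 5 | (2-tert-butoxy-2-oxoethyl)dimethylsulfonium bromide | C[S+](C)CC(=O)OC(C)(C)C.[Br-]
F2 | step 5 | racemic tert-butyl 4-hydroxy-2,3-dihydro-1-benzofuran-2-carboxylate | CC(C)(C)OC(=O)C1Cc2c(cccc2O)O1
F3 | step 2 | 2,6-bis(benzyloxy)benzaldehyde | O=Cc1c(OCc2ccccc2)cccc1OCc3ccccc3
F4 | step 2 | [2,6-bis(benzyloxy)phenyl]methanol | OCc1c(OCc2ccccc2)cccc1OCc3ccccc3
F5 | step 2 | 1,3-bis(benzyloxy)-2-(bromomethyl)benzene | BrCc1c(OCc2ccccc2)cccc1OCc3ccccc3
F6 | step 2 | 1,3-bis(benzyloxy)-2-[(4-methylbenzenesulfonyl)methyl]benzene | Cc1ccc(cc1)S(=O)(=O)Cc1c(OCc2ccccc2)cccc1OCc3ccccc3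
F7 | step 11 | (2R)-5-bromo-2-(2-hydroxypropan-2-yl)-2,3-dihydro-1-benzofuran-4-ol | CC(C)(O)[C@H]1Cc2c(ccc(Br)c2O)O1
F8 | step 11 | 2-[(2R)-4-(benzyloxy)-5-bromo-2,3-dihydro-1-benzofuran-2-yl]propan-2-ol | CC(C)(O)[C@H]1Cc2c(ccc(Br)c2OCc3ccccc3)O1
F9 | step 11 | 2-[(2R)-4-(benzyloxy)-5-(4,4,5,5-tetramethyl-1,3,2-dioxaborolan-2-yl)-2,3-dihydro-1-benzofuran-2-yl]propan-2-ol | CC(C)(O)[C@H]1Cc2c(ccc(B3OC(C)(C)C(C)(C)O3)c2OCc4ccccc4)O1
F10 | step 11 | (2E)-1-[2,4-bis(benzyloxy)-6-hydroxyphenyl]-3-(dimethylamino)prop-2-en-1-one | CN(C)/C=C/C(=O)c1c(O)cc(OCc2ccccc2)cc1OCc3ccccc3
F11 | step 11 | 5,7-bis(benzyloxy)-3-iodo-4H-chromen-4-one | O=c1c(I)coc2cc(OCc3ccccc3)cc(OCc4ccccc4)c12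
F12 | step 6 | methyl (2R)-4-hydroxy-2,3-dihydro-1-benzofuran-2-carboxylate | COC(=O)[C@H]1Cc2c(cccc2O)O1
A1 | alternative 1 | 5,7-bis(benzyloxy)-3-[(2R)-4-(benzyloxy)-2-(2-hydroxypropan-2-yl)-2,3-dihydro-1-benzofuran-5-yl]-2-(trimethylsilyl)-4H-chromen-4-one | CC(C)(O)[C@H]1Cc2c(ccc(-c3c([Si](C)(C)C)oc4cc(OCc5ccccc5)cc(OCc5ccccc5)c4c3=O)c2OCc2ccccc2)O1
A2 | alternative 1 | 2,4-bis(benzyloxy)-6-hydroxybenzaldehyde | O=Cc1c(O)cc(OCc2ccccc2)cc1OCc3ccccc3
A3 | alternative 1 | 2-[(2R)-4-(benzyloxy)-5-[(trimethylsilyl)ethynyl]-2,3-dihydro-1-benzofuran-2-yl]propan-2-ol | CC(C)(O)[C@H]1Cc2c(ccc(C#C[Si](C)(C)C)c2OCc3ccccc3)O1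
A4 | alternative 2 | 2-[(2R)-4-(benzyloxy)-2-[2-(triethylsilyloxy)propan-2-yl]-2,3-dihydro-1-benzofuran-5-yl]-1-[2,4,6-tris(benzyloxy)phenyl]ethan-1-one | CC(C)(O[Si](CC)(CC)CC)[C@H]1Cc2c(ccc(CC(=O)c3c(OCc4ccccc4)cc(OCc4ccccc4)cc3OCc3ccccc3)c2OCc2ccccc2)O1
A5 | alternative 2 | 1,3,5-tris(benzyloxy)-2-iodobenzene | Ic1c(OCc2ccccc2)cc(OCc3ccccc3)cc1OCc4ccccc4
A6 | alternative 2 | {[(2R)-4-(benzyloxy)-2-[2-(triethylsilyloxy)propan-2-yl]-2,3-dihydro-1-benzofuran-5-yl]methyl}zinc chloride | CC(C)(O[Si](CC)(CC)CC)[C@H]1Cc2c(ccc(C[Zn]Cl)c2OCc3ccccc3)O1
A7 | alternative 2 | carbon monoxide | [C-]#[O+]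
A8 | alternative 3 | triethyl({2-[(2R)-4-(triisopropylsilyloxy)-2,3-dihydro-1-benzofuran-2-yl]propan-2-yl}oxy)silane | CC(C)(O[Si](CC)(CC)CC)[C@H]1Cc2c(cccc2O[Si](C(C)C)(C(C)C)C(C)C)O1
A9 | alternative 3 | N'-[(E)-{2-[2-methyl-2-(triethylsilyloxy)propoxy]-6-(triisopropylsilyloxy)phenyl}methylidene]-4-methylbenzenesulfonohydrazide | Cc1ccc(cc1)S(=O)(=O)N/N=C/c1c(OCC(C)(C)O[Si](CC)(CC)CC)cccc1O[Si](C(C)C)(C(C)C)C(C)C
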